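The cyclobutane and cyclopentane of the 2,2a,7,7a-tetrahydro-1H-cyclobuta[a]indene core (C1 = CMe2, C2 = CH–aryl, C2a and C7a = ring-fusion CH, C7 = CH2) conceal a stilbene C=C (C2=C2a) and a prenyl-type C=C (C7a=C1) held 1,6 on adjacent carbons of ring A. Both rings are closed in one intramolecular [2+2] photocycloaddition of an ortho-(1-hydroxy-3-methylbut-2-enyl)stilbene: C2a–C7a forms first, then the 1,4-diradical collapses through the C1–C2 bond between the gem-dimethyl carbon and the catechol-bearing carbon. A temporary (S)-carbinol at C7 steers all three stereocentres by allylic 1,3-strain and is then removed reductively; the intact prenyl group enters afterwards through an aryl bromide.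

Key step: step 8

Remarks
- Ring A locants in the tricyclic compounds: C2b (bonded to C2a), C3, C4, C5, C6, C6a (bonded to C7).
- The configurations are defined by the SMILES strings of the compound list; the stereodescriptors in the names follow from them.
- Abbreviations: TBS = tert-butyldimethylsilyl; TIPS = triisopropylsilyl; (−)-MIB = (2S)-3-exo-morpholinoisoborneol.
- Assumption: the two commercial reagents that deliver carbon atoms of the target (the alkenyl Grignard reagent and prenyl bromide) are numbered as starting materials.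

Step 1
Reactants: 1 diethyl (3,5-dimethoxybenzyl)phosphonate
Product: 2 diethyl (2,6-dibromo-3,5-dimethoxybenzyl)phosphonate
Conditions: NBS (2.1 equiv), MeCN, 0 °C to rt, dark
Reagents that add atoms: N-bromosuccinimide, O=C1CCC(=O)N1Br
Why: Electrophilic aromatic bromination should take both positions ortho to the benzylic carbon, each being para to one methoxy group and ortho to the other, while the position between the two methoxy groups is the most hindered.

Step 2
Reactants: 3 3,4-dihydroxybenzaldehyde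
Product: 4 3,4-bis(tert-butyldimethylsilyloxy)benzaldehyde
Conditions: TBSCl (2.3 equiv), imidazole, DMF, rt
Reagents that add atoms: tert-butyldimethylsilyl chloride, CC(C)(C)[Si](C)(C)Cl
Why: Imidazole-mediated silylation of the two phenols masks the catechol for the base, organolithium and Lewis acid steps and allows its release by fluoride at the end.

Step 3
Reactants: 2 diethyl (2,6-dibromo-3,5-dimethoxybenzyl)phosphonate; 4 3,4-bis(tert-butyldimethylsilyloxy)benzaldehyde
Product: 5 (E)-2,6-dibromo-3,5-dimethoxy-3',4'-bis(tert-butyldimethylsilyloxy)stilbene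
Conditions: NaH, 15-crown-5 (cat.), THF, 0 °C to rt
Reagents that add atoms: none
Why: Horner–Wadsworth–Emmons olefination of the benzylic phosphonate carbanion with the aryl aldehyde should give the (E)-stilbene, the usual outcome for benzylphosphonates, and the non-nucleophilic base spares the aryl silyl ethers.

Step 4
Reactants: 5 (E)-2,6-dibromo-3,5-dimethoxy-3',4'-bis(tert-butyldimethylsilyloxy)stilbene
Product: 7 (E)-3-bromo-2-[3,4-bis(tert-butyldimethylsilyloxy)styryl]-4,6-dimethoxybenzaldehyde, via aryllithium 6 (not isolated)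
Conditions: n-BuLi (1.05 equiv), THF, −78 °C; DMF, −78 to 0 °C; aq. NH4Cl
Reagents that add atoms: N,N-dimethylformamide, CN(C)C=O
Why: Bromine–lithium exchange of one of the two equivalent bromides (one equivalent of n-BuLi, methoxy-stabilised aryllithium) followed by Bouveault formylation with DMF should give the mono-aldehyde and leave the second bromide as the placeholder for the prenyl group.

Step 5
Reactants: 7 (E)-3-bromo-2-[3,4-bis(tert-butyldimethylsilyloxy)styryl]-4,6-dimethoxybenzaldehyde
Product: 8 (E)-3-bromo-6-hydroxy-4-methoxy-2-[3,4-bis(tert-butyldimethylsilyloxy)styryl]benzaldehyde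
Conditions: MgI2·OEt2 (2 equiv), toluene, 60 °C; aq. NH4Cl
Reagents that add atoms: none
Why: Chelation-controlled ether cleavage, in which MgI2 bridges the aldehyde oxygen and the ortho methoxy oxygen so that iodide demethylates only that ether, should differentiate the two ring A oxygens and spare the para methoxy group and the aryl silyl ethers.

Step 6
Reactants: 8 (E)-3-bromo-6-hydroxy-4-methoxy-2-[3,4-bis(tert-butyldimethylsilyloxy)styryl]benzaldehyde
Product: 9 (E)-3-bromo-4-methoxy-6-(triisopropylsilyloxy)-2-[3,4-bis(tert-butyldimethylsilyloxy)styryl]benzaldehyde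
Conditions: TIPSOTf, 2,6-lutidine, CH2Cl2, 0 °C
Reagents that add atoms: triisopropylsilyl trifluoromethanesulfonate, CC(C)[Si](OS(=O)(=O)C(F)(F)F)(C(C)C)C(C)C
Why: Silylation of the hydrogen-bonded phenol with the reactive silyl triflate gives a bulky ether that should not migrate to the neighbouring alkoxide of the next step and that blocks ortho-quinone methide and chromene formation from the allylic carbinol.

Step 7
Reactants: 9 (E)-3-bromo-4-methoxy-6-(triisopropylsilyloxy)-2-[3,4-bis(tert-butyldimethylsilyloxy)styryl]benzaldehyde; 10 (2-methylprop-1-en-1-yl)magnesium bromide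
Product: 11 (1S)-1-{3-bromo-4-methoxy-6-(triisopropylsilyloxy)-2-[(E)-3,4-bis(tert-butyldimethylsilyloxy)styryl]phenyl}-3-methylbut-2-en-1-ol
Conditions: 10 (4 equiv), Zn(OMe)2 (2 equiv), NaOMe, Et2O, rt, centrifugation; then 9, (−)-MIB (10 mol%), toluene, 0 °C to rt; aq. NH4Cl
Reagents that add atoms: none
Why: Amino-alcohol-catalysed enantioselective addition of a salt-free dialkenylzinc reagent to an aryl aldehyde, in which the catalyst formed from (−)-MIB and the diorganozinc is expected to deliver the alkenyl group to the Si face, should give the (S)-carbinol.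

Step 8
Reactants: 11 (1S)-1-{3-bromo-4-methoxy-6-(triisopropylsilyloxy)-2-[(E)-3,4-bis(tert-butyldimethylsilyloxy)styryl]phenyl}-3-methylbut-2-en-1-ol
Product: 13 (2S,2aS,7S,7aS)-3-bromo-2-[3,4-bis(tert-butyldimethylsilyloxy)phenyl]-4-methoxy-1,1-dimethyl-6-(triisopropylsilyloxy)-2,2a,7,7a-tetrahydro-1H-cyclobuta[a]inden-7-ol, via triplet 1,4-diradical 12 (not isolated)
Conditions: [Ir(dF(CF3)ppy)2(dtbbpy)]PF6 (1 mol%), degassed DMSO (0.02 M), blue LEDs (450 nm), rt
Reagents that add atoms: none
Why: Triplet energy transfer from photoexcited [Ir(dF(CF3)ppy)2(dtbbpy)]PF6 to the stilbene C=C gives a twisted triplet whose ring-A-side benzylic carbon (C2a) adds to the inner alkene carbon of the side chain (C7a), and the resulting triplet 1,4-diradical 12 (tertiary radical at C1, catechol-stabilised benzylic radical at C2) undergoes intersystem crossing and recombines through the C1–C2 bond, so that two rings and three stereocentres should arise in one operation. The closest known reaction type is the visible-light, triplet-sensitised intramolecular styrene–alkene [2+2] photocycloaddition of 1,6-dienes to bicyclo[3.2.0]heptanes. The five-membered ring closes by 5-exo-trig radical addition (C2a–C7a, rule of five) and the four-membered ring by 1,4-diradical recombination (C1–C2). C7a and C2a are set by the (S)-carbinol at C7 through allylic 1,3-strain: the carbinol hydrogen eclipses the alkene to avoid the Z-methyl group, ring A and the hydroxyl group then lie on opposite alkene faces, and C2a, being tethered to ring A, must bond anti to the hydroxyl group, with the cis ring fusion enforced by the short tether. C2 is set in the recombination, where the aryl group should take the exo face trans to ring A to avoid the ortho bromine, whatever the alkene geometry after E/Z scrambling. The step needs 1,5- rather than 1,6-closure and a single alkene partner, which the three-atom tether and the deferral of the intact prenyl group as a bromide secure.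

Step 9
Reactants: 13 (2S,2aS,7S,7aS)-3-bromo-2-[3,4-bis(tert-butyldimethylsilyloxy)phenyl]-4-methoxy-1,1-dimethyl-6-(triisopropylsilyloxy)-2,2a,7,7a-tetrahydro-1H-cyclobuta[a]inden-7-ol
Product: 14 (2S,2aR,7aS)-3-bromo-2-[3,4-bis(tert-butyldimethylsilyloxy)phenyl]-4-methoxy-1,1-dimethyl-6-(triisopropylsilyloxy)-2,2a,7,7a-tetrahydro-1H-cyclobuta[a]indene
Conditions: Et3SiH (3 equiv), TFA (5 equiv), CH2Cl2, −40 to 0 °C
Reagents that add atoms: none
Why: Ionic hydrogenation, in which acid ionises the benzylic alcohol to a cation stabilised by the ortho silyloxy and para methoxy groups (too stabilised to gain from cyclobutane ring expansion) and the silane delivers hydride, should erase the auxiliary stereocentre and leave C2, C2a and C7a untouched.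

Step 10
Reactants: 14 (2S,2aR,7aS)-3-bromo-2-[3,4-bis(tert-butyldimethylsilyloxy)phenyl]-4-methoxy-1,1-dimethyl-6-(triisopropylsilyloxy)-2,2a,7,7a-tetrahydro-1H-cyclobuta[a]indene; 15 1-bromo-3-methylbut-2-ene (prenyl bromide)
Product: 18 (2S,2aR,7aS)-2-[3,4-bis(tert-butyldimethylsilyloxy)phenyl]-4-methoxy-1,1-dimethyl-3-(3-methylbut-2-en-1-yl)-6-(triisopropylsilyloxy)-2,2a,7,7a-tetrahydro-1H-cyclobuta[a]indene, via aryllithium 16 (not isolated), via arylcopper 17 (not isolated)
Conditions: t-BuLi (2.1 equiv), THF, −78 °C; CuBr·SMe2 (1.1 equiv), −78 to −40 °C; 15, −40 to 0 °C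
Reagents that add atoms: none
Why: Bromine–lithium exchange, transmetalation with CuBr·SMe2 and allylic substitution of prenyl bromide at its primary carbon (attack at the gem-dimethyl carbon being sterically disfavoured) should install the linear prenyl group without touching a stereocentre or the aryl silyl ethers.

Step 11
Reactants: 18 (2S,2aR,7aS)-2-[3,4-bis(tert-butyldimethylsilyloxy)phenyl]-4-methoxy-1,1-dimethyl-3-(3-methylbut-2-en-1-yl)-6-(triisopropylsilyloxy)-2,2a,7,7a-tetrahydro-1H-cyclobuta[a]indene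
Product: 19 4-[(2S,2aR,7aS)-6-hydroxy-4-methoxy-1,1-dimethyl-3-(3-methylbut-2-en-1-yl)-2,2a,7,7a-tetrahydro-1H-cyclobuta[a]inden-2-yl]benzene-1,2-diol (CNP0236667.1)
Conditions: TBAF (3.5 equiv), AcOH (3.5 equiv), degassed THF, 0 °C
Reagents that add atoms: none
Why: Fluoride-mediated cleavage of the three aryl silyl ethers under acetic acid buffering should free the phenols while protecting the catechol from base-promoted air oxidation and leaving the prenyl alkene and the cyclobutane untouched.

Compound list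
1 | diethyl (3,5-dimethoxybenzyl)phosphonate | CCOP(=O)(OCC)Cc1cc(OC)cc(OC)c1 | starting material
2 | diethyl (2,6-dibromo-3,5-dimethoxybenzyl)phosphonate | CCOP(=O)(OCC)Cc1c(Br)c(OC)cc(OC)c1Br | intermediate
3 | 3,4-dihydroxybenzaldehyde | O=Cc1ccc(O)c(O)c1 | starting material
4 | 3,4-bis(tert-butyldimethylsilyloxy)benzaldehyde | O=Cc1ccc(O[Si](C)(C)C(C)(C)C)c(O[Si](C)(C)C(C)(C)C)c1 | intermediate
5 | (E)-2,6-dibromo-3,5-dimethoxy-3',4'-bis(tert-butyldimethylsilyloxy)stilbene | COc1cc(OC)c(Br)c(/C=C/c2ccc(O[Si](C)(C)C(C)(C)C)c(O[Si](C)(C)C(C)(C)C)c2)c1Br | intermediate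
6 | aryllithium from mono bromine–lithium exchange of 5 (not isolated) | COc1cc(OC)c([Li])c(/C=C/c2ccc(O[Si](C)(C)C(C)(C)C)c(O[Si](C)(C)C(C)(C)C)c2)c1Br | intermediate
7 | (E)-3-bromo-2-[3,4-bis(tert-butyldimethylsilyloxy)styryl]-4,6-dimethoxybenzaldehyde | COc1cc(OC)c(C=O)c(/C=C/c2ccc(O[Si](C)(C)C(C)(C)C)c(O[Si](C)(C)C(C)(C)C)c2)c1Br | intermediate
8 | (E)-3-bromo-6-hydroxy-4-methoxy-2-[3,4-bis(tert-butyldimethylsilyloxy)styryl]benzaldehyde | COc1cc(O)c(C=O)c(/C=C/c2ccc(O[Si](C)(C)C(C)(C)C)c(O[Si](C)(C)C(C)(C)C)c2)c1Br | intermediate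
9 | (E)-3-bromo-4-methoxy-6-(triisopropylsilyloxy)-2-[3,4-bis(tert-butyldimethylsilyloxy)styryl]benzaldehyde | COc1cc(O[Si](C(C)C)(C(C)C)C(C)C)c(C=O)c(/C=C/c2ccc(O[Si](C)(C)C(C)(C)C)c(O[Si](C)(C)C(C)(C)C)c2)c1Br | intermediate
10 | (2-methylprop-1-en-1-yl)magnesium bromide | CC(C)=C[Mg]Br | starting material
11 | (1S)-1-{3-bromo-4-methoxy-6-(triisopropylsilyloxy)-2-[(E)-3,4-bis(tert-butyldimethylsilyloxy)styryl]phenyl}-3-methylbut-2-en-1-ol | COc1cc(O[Si](C(C)C)(C(C)C)C(C)C)c([C@@H](O)C=C(C)C)c(/C=C/c2ccc(O[Si](C)(C)C(C)(C)C)c(O[Si](C)(C)C(C)(C)C)c2)c1Br | intermediate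
12 | triplet 1,4-diradical after C2a–C7a bonding: cis-1,2-disubstituted indan-3-ol with a benzylic radical (future C2) and a tertiary radical (future C1) (not isolated) | COc1cc(O[Si](C(C)C)(C(C)C)C(C)C)c2c(c1Br)[C@@H]([CH]c1ccc(O[Si](C)(C)C(C)(C)C)c(O[Si](C)(C)C(C)(C)C)c1)[C@H]([C@@H]2O)[C](C)C | intermediate
13 | (2S,2aS,7S,7aS)-3-bromo-2-[3,4-bis(tert-butyldimethylsilyloxy)phenyl]-4-methoxy-1,1-dimethyl-6-(triisopropylsilyloxy)-2,2a,7,7a-tetrahydro-1H-cyclobuta[a]inden-7-ol (cis ring fusion, aryl exo and trans to ring A, hydroxyl on the convex face) | COc1cc(O[Si](C(C)C)(C(C)C)C(C)C)c2c(c1Br)[C@@H]1[C@H]([C@@H]2O)C(C)(C)[C@H]1c1ccc(O[Si](C)(C)C(C)(C)C)c(O[Si](C)(C)C(C)(C)C)c1 | intermediate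
14 | (2S,2aR,7aS)-3-bromo-2-[3,4-bis(tert-butyldimethylsilyloxy)phenyl]-4-methoxy-1,1-dimethyl-6-(triisopropylsilyloxy)-2,2a,7,7a-tetrahydro-1H-cyclobuta[a]indene | COc1cc(O[Si](C(C)C)(C(C)C)C(C)C)c2c(c1Br)[C@@H]1[C@H](C2)C(C)(C)[C@H]1c1ccc(O[Si](C)(C)C(C)(C)C)c(O[Si](C)(C)C(C)(C)C)c1 | intermediate
15 | 1-bromo-3-methylbut-2-ene (prenyl bromide) | CC(C)=CCBr | starting material
16 | aryllithium from bromine–lithium exchange of 14 (not isolated) | COc1cc(O[Si](C(C)C)(C(C)C)C(C)C)c2c(c1[Li])[C@@H]1[C@H](C2)C(C)(C)[C@H]1c1ccc(O[Si](C)(C)C(C)(C)C)c(O[Si](C)(C)C(C)(C)C)c1 | intermediate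
17 | arylcopper from transmetalation of 16 (not isolated) | COc1cc(O[Si](C(C)C)(C(C)C)C(C)C)c2c(c1[Cu])[C@@H]1[C@H](C2)C(C)(C)[C@H]1c1ccc(O[Si](C)(C)C(C)(C)C)c(O[Si](C)(C)C(C)(C)C)c1 | intermediate
18 | (2S,2aR,7aS)-2-[3,4-bis(tert-butyldimethylsilyloxy)phenyl]-4-methoxy-1,1-dimethyl-3-(3-methylbut-2-en-1-yl)-6-(triisopropylsilyloxy)-2,2a,7,7a-tetrahydro-1H-cyclobuta[a]indene | COc1cc(O[Si](C(C)C)(C(C)C)C(C)C)c2c(c1CC=C(C)C)[C@@H]1[C@H](C2)C(C)(C)[C@H]1c1ccc(O[Si](C)(C)C(C)(C)C)c(O[Si](C)(C)C(C)(C)C)c1 | intermediate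
19 | 4-[(2S,2aR,7aS)-6-hydroxy-4-methoxy-1,1-dimethyl-3-(3-methylbut-2-en-1-yl)-2,2a,7,7a-tetrahydro-1H-cyclobuta[a]inden-2-yl]benzene-1,2-diol (CNP0236667.1) | COc1cc(O)c2c(c1CC=C(C)C)[C@@H]1[C@H](C2)C(C)(C)[C@H]1c1ccc(O)c(O)c1 | target

Total step count: 11.
Longest linear sequence: 10 steps (from 1 to 19 through steps 1 and 3 to 11; step 2 prepares the aldehyde partner).

The three steps most likely to fail

Risk at step 7: the addition to the doubly ortho-substituted, electron-rich aldehyde may be slow, so that uncatalysed racemic addition or poor facial discrimination erodes the enantiomeric purity on which all later stereocentres depend. Fallback for step 7: it sets out from 9 and comes back to the route at 11. Direct addition of 10 (THF, −78 °C) should give the racemic carbinol 1-{3-bromo-4-methoxy-6-(triisopropylsilyloxy)-2-[(E)-3,4-bis(tert-butyldimethylsilyloxy)styryl]phenyl}-3-methylbut-2-en-1-ol F1. Dess–Martin periodinane (NaHCO3, CH2Cl2, 0 °C) should oxidise F1 to the aryl alkenyl ketone 1-{3-bromo-4-methoxy-6-(triisopropylsilyloxy)-2-[(E)-3,4-bis(tert-butyldimethylsilyloxy)styryl]phenyl}-3-methylbut-2-en-1-one F2. Corey–Bakshi–Shibata reduction of F2 ((R)-Me-CBS oxazaborolidine, catecholborane, toluene, −78 °C), with the twisted di-ortho-substituted aryl group as the large substituent, should then return the (S)-carbinol 11.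

Risk at step 8: the free carbinol may discriminate the two alkene faces insufficiently, and unproductive E/Z isomerisation or disproportionation of the 1,4-diradical (hydrogen transfer from a methyl group) may compete with ring closure. Fallback for step 8: it sets out from 11 and comes back to the route at 14. Silylation (TBSOTf, 2,6-lutidine, CH2Cl2, 0 °C) should give (1S)-1-{3-bromo-4-methoxy-6-(triisopropylsilyloxy)-2-[(E)-3,4-bis(tert-butyldimethylsilyloxy)styryl]phenyl}-3-methylbut-2-en-1-yl tert-butyldimethylsilyl ether F3, whose larger oxygen substituent raises the allylic-strain bias. A hole-catalysed radical-cation [2+2] cycloaddition of F3 (Ru(bpz)3(PF6)2 cat., air, MeNO2, visible light) is a polar stepwise alternative in which the alkene attacks the stilbene radical cation at C2a before the C1–C2 bond closes. It should give (2S,2aS,7S,7aS)-3-bromo-2-[3,4-bis(tert-butyldimethylsilyloxy)phenyl]-7-(tert-butyldimethylsilyloxy)-4-methoxy-1,1-dimethyl-6-(triisopropylsilyloxy)-2,2a,7,7a-tetrahydro-1H-cyclobuta[a]indene F4. Et3SiH/TFA (CH2Cl2, −40 to 0 °C) should then cleave the benzylic C–O bond of F4 reductively to give 14.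

Risk at step 10: the hindered aryllithium may be quenched by proton transfer before it is alkylated, or the allylic substitution may occur with transposition at the tertiary carbon to give the 1,1-dimethylallyl isomer. Fallback for step 10: it sets out from 14 and comes back to the route at 18. A Negishi coupling of 14 with (3-methylbut-2-en-1-yl)zinc bromide (made from 15, zinc dust and LiCl in THF), catalysed by Pd(OAc)2 and the biarylphosphine CPhos in THF at rt, is a linear-selective prenylation of aryl bromides. It avoids strongly basic intermediates and should give 18 directly, so that no new compound arises (entry F0).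

Further compounds
F1 | step 7 | racemic 1-{3-bromo-4-methoxy-6-(triisopropylsilyloxy)-2-[(E)-3,4-bis(tert-butyldimethylsilyloxy)styryl]phenyl}-3-methylbut-2-en-1-ol | COc1cc(O[Si](C(C)C)(C(C)C)C(C)C)c(C(O)C=C(C)C)c(/C=C/c2ccc(O[Si](C)(C)C(C)(C)C)c(O[Si](C)(C)C(C)(C)C)c2)c1Br
F2 | step 7 | 1-{3-bromo-4-methoxy-6-(triisopropylsilyloxy)-2-[(E)-3,4-bis(tert-butyldimethylsilyloxy)styryl]phenyl}-3-methylbut-2-en-1-one | COc1cc(O[Si](C(C)C)(C(C)C)C(C)C)c(C(=O)C=C(C)C)c(/C=C/c2ccc(O[Si](C)(C)C(C)(C)C)c(O[Si](C)(C)C(C)(C)C)c2)c1Br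
F3 | step 8 | (1S)-1-{3-bromo-4-methoxy-6-(triisopropylsilyloxy)-2-[(E)-3,4-bis(tert-butyldimethylsilyloxy)styryl]phenyl}-3-methylbut-2-en-1-yl tert-butyldimethylsilyl ether | COc1cc(O[Si](C(C)C)(C(C)C)C(C)C)c([C@@H](O[Si](C)(C)C(C)(C)C)C=C(C)C)c(/C=C/c2ccc(O[Si](C)(C)C(C)(C)C)c(O[Si](C)(C)C(C)(C)C)c2)c1Br
F4 | step 8 | (2S,2aS,7S,7aS)-3-bromo-2-[3,4-bis(tert-butyldimethylsilyloxy)phenyl]-7-(tert-butyldimethylsilyloxy)-4-methoxy-1,1-dimethyl-6-(triisopropylsilyloxy)-2,2a,7,7a-tetrahydro-1H-cyclobuta[a]indene | COc1cc(O[Si](C(C)C)(C(C)C)C(C)C)c2c(c1Br)[C@@H]1[C@H]([C@@H]2O[Si](C)(C)C(C)(C)C)C(C)(C)[C@H]1c1ccc(O[Si](C)(C)C(C)(C)C)c(O[Si](C)(C)C(C)(C)C)c1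
F0 | step 10 | none | none
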